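**Retrosynthetic overview**
1. Target 22 ⇐ aryl silyl ether 21 ⇐ Evans–Tishchenko reaction of β-hydroxy enone 18 with silylated vanillin 20, which makes the C6 carbinol and the C8 vanillate in one step.
2. 18 ⇐ ten-membered ketone 17 ⇐ anionic oxy-Cope ring expansion (C8–C9 formed, C6–C1 broken) of the cis-1,2-dialkenylcyclohexenol 14. The six-membered ring comes from carvone; the only ring-forming event is the 6 → 10 expansion.
3. 14 ⇐ (S)-carvone 5 + bromo enol ether 4: α'-alkenylation, then α'-hydroxylation anti to the isopropenyl group (oxygen last, so the two alkenyl groups end cis), then enone → ring alkene via conjugate reduction, enol triflate and formate reduction.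
4. 4 ⇐ 3-methylbutanal 1 (α-bromination, enolate O-alkylation).

Assumption: ring atoms are called C1–C10 in germacrane numbering (C6 carbinol, C7 isopropyl, C8 ester carbon), and centres that are made trigonal later are carried on as epimer mixtures.

**Step 1**
Reactants: 1 3-methylbutanal
Product: 2 2-bromo-3-methylbutanal (racemic)
Conditions: Br2 (1.0 equiv), 1,4-dioxane (cat.), Et2O, 0 °C
Reagents that add atoms: bromine, BrBr
Why: Electrophilic α-bromination of the aldehyde through its enol; the new centre is racemic and irrelevant because it becomes trigonal in step 2.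

**Step 2**
Reactants: 2 2-bromo-3-methylbutanal
Product: 4 (Z)-2-bromo-1-[(4-methoxybenzyl)oxy]-3-methylbut-1-ene, via potassium enolate 3 (not isolated)
Conditions: KN(SiMe3)2 (0.98 equiv), THF–DMPU, −78 °C; then 4-methoxybenzyl bromide, −78 → 0 °C
Reagents that add atoms: 4-methoxybenzyl bromide, COc1ccc(CBr)cc1
Why: Enolate O-alkylation (Williamson type): the carbon terminus is blocked by Br and i-Pr so the benzylic bromide is taken at oxygen, and the enolate oxygen lies trans to the larger isopropyl group, giving mainly the Z ether (O cis to Br), purified by chromatography.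

**Step 3**
Reactants: 5 (S)-(+)-carvone; 4 (Z)-2-bromo-1-[(4-methoxybenzyl)oxy]-3-methylbut-1-ene
Product: 7 (5S,6S)-6-[(Z)-1-[(4-methoxybenzyl)oxy]-3-methylbut-1-en-2-yl]-2-methyl-5-(prop-1-en-2-yl)cyclohex-2-en-1-one (6-epimer carried along), via lithium enolate 6 (not isolated)
Conditions: LiN(SiMe3)2 (2.1 equiv), THF, −78 °C; then Pd2(dba)3 (2.5 mol %), P(t-Bu)3 (10 mol %), 4 (1.1 equiv), −78 → 40 °C; pH 7 buffer
Reagents that add atoms: none
Why: Palladium-catalysed α-alkenylation of a ketone enolate (enolate cross-coupling) at the only α'-position, with retention of the Z alkene; the new C6 centre (mainly trans to isopropenyl) is erased in step 4.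

**Step 4**
Reactants: 7 alkenyl carvone
Product: 10 (5R,6S)-6-[(Z)-1-[(4-methoxybenzyl)oxy]-3-methylbut-1-en-2-yl]-2-methyl-5-(prop-1-en-2-yl)-6-[(trimethylsilyl)oxy]cyclohex-2-en-1-one, via potassium dienolate 8 (not isolated), via potassium alkoxide 9 (not isolated)
Conditions: KN(SiMe3)2 (1.2 equiv), THF, −78 °C; 2-(phenylsulfonyl)-3-phenyloxaziridine; then Me3SiCl, −78 → 0 °C
Reagents that add atoms: 2-(phenylsulfonyl)-3-phenyloxaziridine, O=S(=O)(N1OC1c1ccccc1)c1ccccc1; chlorotrimethylsilane, C[Si](C)(C)Cl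
Why: Davis α-hydroxylation of the extended enolate at its α-carbon, the oxaziridine approaching the face opposite the adjacent isopropenyl group, so that O is trans and the alkenyl group cis to it (6S), followed by in-flask O-silylation.

**Step 5**
Reactants: 10 silyloxy enone
Product: 12 (5R,6S)-6-[(Z)-1-[(4-methoxybenzyl)oxy]-3-methylbut-1-en-2-yl]-2-methyl-5-(prop-1-en-2-yl)-6-[(trimethylsilyl)oxy]cyclohex-1-en-1-yl trifluoromethanesulfonate, via lithium enolate 11 (not isolated)
Conditions: LiBH(s-Bu)3 (1.1 equiv), THF, −78 °C; then N-(5-chloropyridin-2-yl)triflimide, −78 → 0 °C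
Reagents that add atoms: N-(5-chloropyridin-2-yl)-1,1,1-trifluoro-N-(trifluoromethylsulfonyl)methanesulfonamide, O=S(=O)(N(c1ccc(Cl)cn1)S(=O)(=O)C(F)(F)F)C(F)(F)F
Why: Conjugate (1,4) reduction of the enone by the bulky borohydride gives one regiodefined enolate, which is O-triflated; no stereocentre is formed or touched.

**Step 6**
Reactants: 12 enol triflate
Product: 14 (1S,6R)-1-[(Z)-1-[(4-methoxybenzyl)oxy]-3-methylbut-1-en-2-yl]-3-methyl-6-(prop-1-en-2-yl)cyclohex-2-en-1-ol, via silyl ether 13 (not isolated)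
Conditions: Pd(OAc)2 (5 mol %), PPh3 (10 mol %), Bu3N, HCO2H, DMF, 60 °C; then K2CO3 (cat.), MeOH, 0 °C
Reagents that add atoms: none
Why: Palladium-catalysed formate reduction of the enol triflate (C–OTf to C–H) makes the trisubstituted ring alkene, whose cis ring geometry is the future (Z)-C4=C5 bond, then mild methanolysis frees the tertiary alcohol; no stereocentre changes.

**Step 7**
Reactants: 14 cis-dialkenyl cyclohexenol
Product: 17 (2Z,6Z,9R,10S)-9-[(4-methoxybenzyl)oxy]-3,7-dimethyl-10-(propan-2-yl)cyclodeca-2,6-dien-1-one, via potassium alkoxide 15 (not isolated), via potassium enolate 16 (not isolated)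
Conditions: KN(SiMe3)2 (1.1 equiv), THF, −78 → 0 °C; then AcOH, −78 °C
Reagents that add atoms: none
Why: Anionic oxy-Cope rearrangement (6 → 10 ring expansion) through a chair in which K+ bridges the alkoxide and the enol-ether oxygen, the isopropenyl group is equatorial on the cyclohexene and the ring CH2 axial on the chair: this gives the (Z)-C1=C10 alkene, relays the isopropenyl-bearing stereocentre to C8 (R), and cold protonation on the open outer face of the enolate sets C7 trans to the C8 ether.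

**Step 8**
Reactants: 17 ten-membered ketone
Product: 18 (2Z,6Z,9R,10S)-9-hydroxy-3,7-dimethyl-10-(propan-2-yl)cyclodeca-2,6-dien-1-one
Conditions: DDQ (1.3 equiv), CH2Cl2–pH 7 phosphate buffer (10:1), 0 °C
Reagents that add atoms: none
Why: Oxidative 4-methoxybenzyl ether cleavage by DDQ via the benzylic oxocarbenium ion and its hemiacetal, neutral enough to leave the β-hydroxy ketone and both stereocentres untouched.

**Step 9**
Reactants: 19 vanillin
Product: 20 4-[(tert-butyldimethylsilyl)oxy]-3-methoxybenzaldehyde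
Conditions: t-BuMe2SiCl, imidazole, DMF, 25 °C
Reagents that add atoms: tert-butylchlorodimethylsilane, CC(C)(C)[Si](C)(C)Cl
Why: Imidazole-promoted silylation of the phenol; no stereocentre.

**Step 10**
Reactants: 18 β-hydroxy enone; 20 silylated vanillin
Product: 21 (1R,3Z,7Z,9R,10R)-9-hydroxy-3,7-dimethyl-10-(propan-2-yl)cyclodeca-3,7-dien-1-yl 4-[(tert-butyldimethylsilyl)oxy]-3-methoxybenzoate
Conditions: SmI2 (0.3 equiv), 20 (5 equiv), THF, −10 °C
Reagents that add atoms: none
Why: Evans–Tishchenko reduction: the samarium-bound hemiacetal of aldehyde 20 on O8 delivers its hydride intramolecularly to the C6 ketone through a chair chelate, giving the 1,3-anti (6R) alcohol and leaving the aroyl group on O8 in one operation.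

**Step 11**
Reactants: 21 silylated ester
Product: 22 (1R,3Z,7Z,9R,10R)-9-hydroxy-3,7-dimethyl-10-(propan-2-yl)cyclodeca-3,7-dien-1-yl 4-hydroxy-3-methoxybenzoate (target)
Conditions: Bu4NF (1.1 equiv), AcOH (1.2 equiv), THF, 0 °C
Reagents that add atoms: none
Why: Fluoride cleavage of the aryl silyl ether, buffered with acetic acid so that the phenoxide cannot trigger acyl migration or ester loss; no stereocentre changes.

**Compound list**
1 | 3-methylbutanal | CC(C)CC=O | starting material
2 | 2-bromo-3-methylbutanal (racemic) | CC(C)C(Br)C=O | intermediate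
3 | potassium (Z)-2-bromo-3-methylbut-1-en-1-olate | [K+].[O-]/C=C(\Br)C(C)C | intermediate
4 | (Z)-2-bromo-1-[(4-methoxybenzyl)oxy]-3-methylbut-1-ene | COc1ccc(CO/C=C(\Br)C(C)C)cc1 | intermediate
5 | (S)-(+)-carvone | CC1=CC[C@@H](CC1=O)C(C)=C | starting material
6 | lithium (3S)-6-methyl-3-(prop-1-en-2-yl)cyclohexa-1,5-dien-1-olate (kinetic α'-enolate of 5) | CC1=CC[C@H](C(C)=C)C=C1[O-].[Li+] | intermediate
7 | (5S,6S)-6-[(Z)-1-[(4-methoxybenzyl)oxy]-3-methylbut-1-en-2-yl]-2-methyl-5-(prop-1-en-2-yl)cyclohex-2-en-1-one | O=C1C(C)=CC[C@H](C(C)=C)[C@H]1/C(C(C)C)=C\OCc2ccc(OC)cc2 | intermediate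
8 | potassium dienolate of 7 | [K+].[O-]C1=C(/C(C(C)C)=C\OCc2ccc(OC)cc2)[C@@H](C(C)=C)CC=C1C | intermediate
9 | potassium (5R,6S)-6-oxido ketone (alkoxide of the α'-hydroxy enone) | O=C1C(C)=CC[C@H](C(C)=C)[C@]1([O-])/C(C(C)C)=C\OCc2ccc(OC)cc2.[K+] | intermediate
10 | (5R,6S)-6-[(Z)-1-[(4-methoxybenzyl)oxy]-3-methylbut-1-en-2-yl]-2-methyl-5-(prop-1-en-2-yl)-6-[(trimethylsilyl)oxy]cyclohex-2-en-1-one | O=C1C(C)=CC[C@H](C(C)=C)[C@]1(O[Si](C)(C)C)/C(C(C)C)=C\OCc2ccc(OC)cc2 | intermediate
11 | lithium enolate from conjugate reduction of 10 | [Li+].[O-]C1=C(C)CC[C@H](C(C)=C)[C@]1(O[Si](C)(C)C)/C(C(C)C)=C\OCc2ccc(OC)cc2 | intermediate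
12 | (5R,6S)-6-[(Z)-1-[(4-methoxybenzyl)oxy]-3-methylbut-1-en-2-yl]-2-methyl-5-(prop-1-en-2-yl)-6-[(trimethylsilyl)oxy]cyclohex-1-en-1-yl trifluoromethanesulfonate | O=S(=O)(OC1=C(C)CC[C@H](C(C)=C)[C@]1(O[Si](C)(C)C)/C(C(C)C)=C\OCc2ccc(OC)cc2)C(F)(F)F | intermediate
13 | trimethylsilyl ether of 14 | C1=C(C)CC[C@H](C(C)=C)[C@]1(O[Si](C)(C)C)/C(C(C)C)=C\OCc2ccc(OC)cc2 | intermediate
14 | (1S,6R)-1-[(Z)-1-[(4-methoxybenzyl)oxy]-3-methylbut-1-en-2-yl]-3-methyl-6-(prop-1-en-2-yl)cyclohex-2-en-1-ol | C1=C(C)CC[C@H](C(C)=C)[C@]1(O)/C(C(C)C)=C\OCc2ccc(OC)cc2 | intermediate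
15 | potassium alkoxide of 14 | C1=C(C)CC[C@H](C(C)=C)[C@]1([O-])/C(C(C)C)=C\OCc2ccc(OC)cc2.[K+] | intermediate
16 | potassium enolate of 17 (C6=C7 enolate, ring-trans) | COc1ccc(CO[C@@H]2C/C(C)=C\CC/C(C)=C\C(\[O-])=C2/C(C)C)cc1.[K+] | intermediate
17 | (2Z,6Z,9R,10S)-9-[(4-methoxybenzyl)oxy]-3,7-dimethyl-10-(propan-2-yl)cyclodeca-2,6-dien-1-one | COc1ccc(CO[C@@H]2C/C(C)=C\CC/C(C)=C\C(=O)[C@H]2C(C)C)cc1 | intermediate
18 | (2Z,6Z,9R,10S)-9-hydroxy-3,7-dimethyl-10-(propan-2-yl)cyclodeca-2,6-dien-1-one | O[C@@H]1C/C(C)=C\CC/C(C)=C\C(=O)[C@H]1C(C)C | intermediate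
19 | vanillin | COc1cc(C=O)ccc1O | starting material
20 | 4-[(tert-butyldimethylsilyl)oxy]-3-methoxybenzaldehyde | COc1cc(C=O)ccc1O[Si](C)(C)C(C)(C)C | intermediate
21 | (1R,3Z,7Z,9R,10R)-9-hydroxy-3,7-dimethyl-10-(propan-2-yl)cyclodeca-3,7-dien-1-yl 4-[(tert-butyldimethylsilyl)oxy]-3-methoxybenzoate | COc1cc(C(=O)O[C@@H]2C/C(C)=C\CC/C(C)=C\[C@@H](O)[C@H]2C(C)C)ccc1O[Si](C)(C)C(C)(C)C | intermediate
22 | (1R,3Z,7Z,9R,10R)-9-hydroxy-3,7-dimethyl-10-(propan-2-yl)cyclodeca-3,7-dien-1-yl 4-hydroxy-3-methoxybenzoate | COc1cc(C(=O)O[C@@H]2C/C(C)=C\CC/C(C)=C\[C@@H](O)[C@H]2C(C)C)ccc1O | target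

**Step count and risk**
Total steps: 11. Longest linear sequence: 10 (steps 1–8, 10, 11); from carvone it is 8.

The three steps most likely to fail:

Step 3. The bromide is hindered and electron-rich, excess amide base could strip HBr from 4 to give the ynol ether, and the cross-conjugated enolate could scramble. The fallback sets out from 5 (still using 4) and comes back at 7. Carvone is converted with LiN(i-Pr)2 and Me3SiCl at −78 °C into the kinetic silyl dienol ether F1. This is coupled with 4 without any strong base, using Bu3SnF and PdCl2[P(o-tolyl)3]2 in toluene at 80 °C, through the neutral tributyltin enolate F2 formed in the flask. The result is 7, with the enol-ether geometry never exposed to a dienolate.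

Step 7. A boat or the alternative chair would give the wrong C8 or an E alkene, and the β-alkoxy enolate could lose 4-methoxybenzyl oxide. The fallback sets out from 13 (isolated by leaving out the methanolysis of step 6) and comes back at 17. The silyl ether is rearranged thermally (neutral siloxy-Cope, toluene, 180 °C, sealed tube) to the ten-membered silyl enol ether F3, so no free enolate is present. F3 is then cleaved with Bu4NF in the presence of AcOH at −78 °C to give 17.

Step 10. The cyclic hydride-transfer chelate may not form well on the ten-membered ring with the axial isopropyl group, and the electron-rich aldehyde is a slow hydride donor. The fallback sets out from 18 (and 20) and comes back at 21. Aldehyde 20 is oxidised with NaClO2, NaH2PO4 and 2-methylbut-2-ene to the acid F4. F4 is esterified onto the C8 hydroxyl of 18 with dicyclohexylcarbodiimide and catalytic 4-dimethylaminopyridine at 0 °C to give the keto ester F5. F5 is reduced with NaBH4 and CeCl3·7H2O in MeOH at −78 °C. Hydride is expected on the outer face, anti to the C8 ring branch (Felkin–Anh), giving 21; any 6-epimer is recycled by MnO2 oxidation.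

**Further compounds**
F1 | step 3 | trimethyl{[(3S)-6-methyl-3-(prop-1-en-2-yl)cyclohexa-1,5-dien-1-yl]oxy}silane | CC1=CC[C@H](C(C)=C)C=C1O[Si](C)(C)C
F2 | step 3 | tributyl{[(3S)-6-methyl-3-(prop-1-en-2-yl)cyclohexa-1,5-dien-1-yl]oxy}stannane | CC1=CC[C@H](C(C)=C)C=C1O[Sn](CCCC)(CCCC)CCCC
F3 | step 7 | trimethylsilyl enol ether of 17 (C6=C7 enol ether, ring-trans) | COc1ccc(CO[C@@H]2C/C(C)=C\CC/C(C)=C\C(\O[Si](C)(C)C)=C2/C(C)C)cc1
F4 | step 10 | 4-[(tert-butyldimethylsilyl)oxy]-3-methoxybenzoic acid | COc1cc(C(=O)O)ccc1O[Si](C)(C)C(C)(C)C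
F5 | step 10 | (1R,3Z,7Z,10S)-3,7-dimethyl-9-oxo-10-(propan-2-yl)cyclodeca-3,7-dien-1-yl 4-[(tert-butyldimethylsilyl)oxy]-3-methoxybenzoate | COc1cc(C(=O)O[C@@H]2C/C(C)=C\CC/C(C)=C\C(=O)[C@H]2C(C)C)ccc1O[Si](C)(C)C(C)(C)C
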